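At 40.0 s the spring flask you are taking over stands at 44.7% product and 53.8% substrate, both in percent of the substrate charged.

| setting | spring | noon | flask |
|---|---|---|---|
| substrate | 0.25 M | 0.38 M | 0.25 M |
| gas phase | 30 mM (held) | 30 mM (held) | 30 mM (held) |
| catalyst | 1 mol% | 1 mol% | 1 mol% |
| remark | the very flask that is asked about, followed so far | run made earlier |  |
| time |  |  | 2.0 min |

- spring (time / s: product / %, substrate / %): 10.0: 11.0, 90.8; 15.0: 17.0, 83.7; 40.0: 44.7, 53.8
- noon (time / s: product / %, substrate / %): 12.0: 11.1, 89.3; 25.0: 23.5, 75.4; 40.0: 37.1, 64.6; 50.0: 46.5, 54.5

(scatter of a reading: 1 percentage point)

1. the product standing at 2.0 min, as a percentage of the substrate charged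
2. concentration of dissolved gas in solution at 2.0 min, in percent of saturation

- at the start none of the gas is dissolved
- the analysis behind the earlier runs scatters by 1 percentage point, standard deviation
- steps under discussion: substrate + dissolved gas + catalyst -> catalyst + product; gas phase <-> dissolved gas

I replace the curve by its mean, the straight line from the start through that last reading. It reaches full conversion at τ = 89.5 s, the run-out time: how long the charge lasts at the mean rate. As a check, the line gives 16.8% at 15.0 s, where I read 17.0%, with a scatter of 1 percentage point. The noon run, with more substrate, gives a longer 108 s, so I keep the spring value.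

Leave the stirrer and the gas line alone. Saturated solution holds 30 mM of dissolved gas, which at the mean rate lasts 10.7 s, shorter than τ, so gas must keep crossing over from the gas phase.

When you come at 2.0 min, τ has passed by 30.5 s. I expect product a little short of 100 %, with a small tail of substrate.

The forecast says 98% product and 93% of saturation, since “With little substrate left, consumption collapses and the gas recovers quickly”.

The spring flask gives 96.6% product and dissolved gas at 85.6% of saturation, with 3.4% substrate left.

    substrate + dissolved gas + catalyst → catalyst + product (k = 800 /M²/s)
    gas phase ⇌ dissolved gas, rate k2*(csat - [dissolved gas]) (kL = 0.140 /s)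

The line holds at 1.00 min, where τ gives 67.0% and the flask holds 65.7% product, and τ of 89.5 s is shorter than the 2.0 min asked. At that asked time the crossing from the gas phase delivers dissolved gas 1.39 times as fast as the reaction takes it, each step taken net, with 0.0257 M of dissolved gas in solution. For a reading at 30 s, τ gives 33.5% product, and that reading holds 34.9%.

Readings and results come from a simulation from invented constants; scatter was added.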